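**Strategy.** Everything rests on growing the central arene, ring B, directly on the ether oxygen of ring A. Ring B (B1 lactone C–O, B2 ether C–O, B3 CH, B4 pyranone C–O, B5 acyl carbon, B6 C–CH3) is a hydroquinone monoether: oxygens para on B1 and B4, the ring A aryloxy group on B2, methyl on B6. A Dötz benzannulation builds this array from a methoxy(propenyl)carbene complex of zerovalent chromium, one CO ligand and the ethynyl ether of the ring A formyl salicylate, forging B3–B4, B1–B2 and B1–B6 and leaving B1 as the free hydroxyl that ring D, the dioxepinone, needs. Ring C is closed last at B5.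

Key step: step 7

Ring names: ring A is the formyl arene, whose carbons are referred to by their substituents (methyl carbon, CH, hydroxyl carbon, formyl carbon, ether carbon, carboxyl carbon); ring B is the central arene with B1–B6 as defined above; ring C is the pyranone; ring D is the dioxepinone. The target has no stereocentre.

Assumption: (E)-1-bromoprop-1-ene is used as the single E isomer; the alkene geometry is lost on aromatisation in any case.

Design remarks:
- The aryl ethynyl ether is made by bromination and twofold dehydrobromination of the aryl vinyl ether, the long-established entry to aryloxyacetylenes, so that no C–O bond has to be made at an alkyne carbon.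
- The aldehyde is carried unprotected. It is non-enolisable and flanked by two ortho oxygen substituents.
- Ring C is introduced by Friedel–Crafts acylation of the B4 methyl ether, not of the free phenol, so that the choice between B5 and B3 is under steric, kinetic control.

**Step 1**
Reactants: 1 methyl orsellinate (methyl 2,4-dihydroxy-6-methylbenzoate)
Product: 2 methyl 2-hydroxy-4-methoxy-6-methylbenzoate
Conditions: MeI (1.05 equiv), K2CO3, acetone, reflux
Reagents that add atoms: iodomethane, CI
Why: Williamson methylation should select the 4-hydroxyl, because the 2-hydroxyl is hydrogen-bonded to the ester carbonyl and is the less acidic and more hindered site.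

**Step 2**
Reactants: 2 methyl 2-hydroxy-4-methoxy-6-methylbenzoate
Product: 3 methyl 3-formyl-2-hydroxy-4-methoxy-6-methylbenzoate
Conditions: Cl2CHOMe, TiCl4, CH2Cl2, 0 → 23 °C; then aq. HCl
Reagents that add atoms: dichloro(methoxy)methane, COC(Cl)Cl; water, O
Why: Rieche formylation, in which the titanium phenoxide–ester chelate should deliver the electrophile to position 3 of the benzoate, the only free position ortho to the phenol and one also activated by the ortho methoxy group, before hydrolysis of the α-chloro ether unveils the aldehyde.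

**Step 3**
Reactants: 3 methyl 3-formyl-2-hydroxy-4-methoxy-6-methylbenzoate; 4 1,2-dibromoethane (fivefold excess)
Product: 5 methyl 2-(2-bromoethoxy)-3-formyl-4-methoxy-6-methylbenzoate
Conditions: K2CO3, DMF, 70 °C
Reagents that add atoms: none
Why: SN2 O-alkylation of the acidic phenoxide, with the excess of dibromide suppressing the bis-aryl ether.

**Step 4**
Reactants: 5 methyl 2-(2-bromoethoxy)-3-formyl-4-methoxy-6-methylbenzoate
Product: 6 methyl 2-(ethenyloxy)-3-formyl-4-methoxy-6-methylbenzoate
Conditions: KOt-Bu (1.2 equiv), THF, 0 °C
Reagents that add atoms: none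
Why: Bimolecular β-elimination of HBr from a 2-bromoethyl aryl ether by a bulky alkoxide is the standard route to aryl vinyl ethers, and the shielded, non-enolisable aldehyde and the di-ortho-substituted ester should not be attacked at 0 °C.

**Step 5**
Reactants: 6 methyl 2-(ethenyloxy)-3-formyl-4-methoxy-6-methylbenzoate
Product: 8 methyl 2-(ethynyloxy)-3-formyl-4-methoxy-6-methylbenzoate, via 1,2-dibromoethyl ether 7 (not isolated)
Conditions: Br2 (1.0 equiv), CH2Cl2, −78 °C; then KOt-Bu (3 equiv), THF, −78 → 0 °C; NH4Cl quench; filtration through Et3N-deactivated silica, used at once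
Reagents that add atoms: none
Why: Bromine should add to the enol ether double bond far faster than it substitutes the deactivated ring, and twofold base-induced loss of HBr from an α,β-dibromoethyl aryl ether is the classical preparation of aryloxyacetylenes.

**Step 6**
Reactants: 9 hexacarbonylchromium, Cr(CO)6; 10 (E)-1-bromoprop-1-ene
Product: 13 pentacarbonyl[(2E)-1-methoxybut-2-en-1-ylidene]chromium, via (E)-prop-1-enyllithium 11 (not isolated), via lithium pentacarbonyl(but-2-enoyl)chromate 12 (not isolated)
Conditions: t-BuLi (2 equiv), Et2O, −78 °C; Cr(CO)6, Et2O, −78 → 23 °C; MeOSO2CF3, CH2Cl2, 0 °C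
Reagents that add atoms: methyl trifluoromethanesulfonate, COS(=O)(=O)C(F)(F)F
Why: Fischer carbene synthesis, in which bromine–lithium exchange retains the E geometry, the alkenyllithium adds to a CO ligand and the hard methylating agent alkylates the acyl chromate on oxygen.

**Step 7**
Reactants: 8 methyl 2-(ethynyloxy)-3-formyl-4-methoxy-6-methylbenzoate; 13 pentacarbonyl[(2E)-1-methoxybut-2-en-1-ylidene]chromium (1.3 equiv)
Product: 15 methyl 3-formyl-2-(2-hydroxy-5-methoxy-3-methylphenoxy)-4-methoxy-6-methylbenzoate, via Cr(CO)3-bound phenol 14 (not isolated)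
Conditions: THF (0.05 M), 50 °C, argon, slow addition of 8 to 13; then air, MeCN, 23 °C
Reagents that add atoms: none
Why: Proposed new method: the closest known reaction is the Dötz benzannulation of alkenyl(alkoxy)carbene complexes of chromium with terminal alkynes, extended here to an aryl ethynyl ether, whose polarisation (nucleophilic terminal carbon) and bulk should both send the CH terminus to the electrophilic carbene carbon (B3–B4) and leave the aryloxy-bearing carbon as the new carbene centre. Thermal loss of one CO from 13 opens a coordination site, the alkyne inserts to give a chromium-bound dienylcarbene, CO migrates onto the aryloxy carbene carbon (B1–B2) to give an η4-dienylketene, and ring B closes by 6π electrocyclisation of that ketene onto the propenyl terminus (B1–B6), followed by enolisation to the phenol. No stereocentre is formed and the propenyl geometry is erased on aromatisation. The selectivity needed is regiochemical, aryloxy next to the CO-derived carbon, and it should be secured because the steric and the electronic bias of the ynol ether point the same way; benzannulation must also outrun [2+2] addition of the electron-rich alkyne to the carbene's alkene and uptake of a second alkyne, which THF at 50 °C and slow addition of 8 should favour. The shielded aldehyde and the hindered ester of ring A should stay bystanders, and an aryl ynol ether has no retro-ene path to a ketene. Air should release the Cr(CO)3 fragment from 14 without oxidising the 4-methoxyphenol, which rules out stronger oxidants in the work-up.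

**Step 8**
Reactants: 15 methyl 3-formyl-2-(2-hydroxy-5-methoxy-3-methylphenoxy)-4-methoxy-6-methylbenzoate
Product: 16 3-formyl-2-(2-hydroxy-5-methoxy-3-methylphenoxy)-4-methoxy-6-methylbenzoic acid
Conditions: LiI (5 equiv), EtOAc, reflux; then aq. HCl
Reagents that add atoms: none
Why: Lithium-assisted SN2 attack of iodide on the ester methyl group should cleave a di-ortho-substituted benzoate that resists saponification, while the aldehyde, the phenol and the aryl methyl ethers are left alone.

**Step 9**
Reactants: 16 3-formyl-2-(2-hydroxy-5-methoxy-3-methylphenoxy)-4-methoxy-6-methylbenzoic acid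
Product: 17 3,7-dimethoxy-1,9-dimethyl-11-oxo-11H-dibenzo[b,e][1,4]dioxepine-4-carbaldehyde (the depsidone: ring A carries methyl at position 1, methoxy at position 3 and formyl at position 4; ring B carries methoxy at position 7, which is B4, and methyl at position 9, which is B6)
Conditions: EDC·HCl, DMAP, CH2Cl2 (0.005 M), 23 °C
Reagents that add atoms: none
Why: Carbodiimide (Steglich-type) lactonisation onto the only free hydroxyl, B1, which sits ortho to the ether link, should close the seven-membered ring without the strong acid that could divert the activated acid to a xanthone by C-acylation at B3.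

**Step 10**
Reactants: 17 3,7-dimethoxy-1,9-dimethyl-11-oxo-11H-dibenzo[b,e][1,4]dioxepine-4-carbaldehyde; 18 3-methylbut-2-enoyl chloride (1.5 equiv)
Product: 19 3,7-dimethoxy-1,9-dimethyl-8-(3-methylbut-2-enoyl)-11-oxo-11H-dibenzo[b,e][1,4]dioxepine-4-carbaldehyde
Conditions: AlCl3 (3.5 equiv), CH2Cl2, −20 → 0 °C
Reagents that add atoms: none
Why: Friedel–Crafts acylation under kinetic control should go to B5 (position 8 of the depsidone), which is ortho to the B4 methoxy group and para to the B2 ether oxygen, whereas B3 lies between two oxygen substituents like the unreactive 2-position of a resorcinol diether and ring A is deactivated by its two carbonyl groups; any ether cleavage next to a carbonyl at this stage only anticipates step 11.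

**Step 11**
Reactants: 19 3,7-dimethoxy-1,9-dimethyl-8-(3-methylbut-2-enoyl)-11-oxo-11H-dibenzo[b,e][1,4]dioxepine-4-carbaldehyde
Product: 21 mollicellin B, via hydroxy enone 20 (not isolated)
Conditions: BBr3 (6 equiv), CH2Cl2, −78 → 0 °C; aq. NaHCO3; then Et3N, CH2Cl2, 23 °C
Reagents that add atoms: none
Why: BBr3 should cleave both aryl methyl ethers, each ortho to a carbonyl group and so assisted by chelation, without opening the aryl lactone at or below 0 °C, and the freed B4 phenol should then add to the β,β-dimethyl enone in a 6-endo-trig oxa-Michael closure that forms the 2,2-dimethylchroman-4-one of ring C.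

**Compound list**

1 | methyl orsellinate (methyl 2,4-dihydroxy-6-methylbenzoate) | COC(=O)c1c(C)cc(O)cc1O | starting material
2 | methyl 2-hydroxy-4-methoxy-6-methylbenzoate | COC(=O)c1c(C)cc(OC)cc1O | intermediate
3 | methyl 3-formyl-2-hydroxy-4-methoxy-6-methylbenzoate | COC(=O)c1c(C)cc(OC)c(C=O)c1O | intermediate
4 | 1,2-dibromoethane | BrCCBr | starting material
5 | methyl 2-(2-bromoethoxy)-3-formyl-4-methoxy-6-methylbenzoate | COC(=O)c1c(C)cc(OC)c(C=O)c1OCCBr | intermediate
6 | methyl 2-(ethenyloxy)-3-formyl-4-methoxy-6-methylbenzoate | COC(=O)c1c(C)cc(OC)c(C=O)c1OC=C | intermediate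
7 | methyl 2-(1,2-dibromoethoxy)-3-formyl-4-methoxy-6-methylbenzoate (racemic, not isolated) | COC(=O)c1c(C)cc(OC)c(C=O)c1OC(Br)CBr | intermediate
8 | methyl 2-(ethynyloxy)-3-formyl-4-methoxy-6-methylbenzoate | COC(=O)c1c(C)cc(OC)c(C=O)c1OC#C | intermediate
9 | hexacarbonylchromium, Cr(CO)6 | O=C=[Cr](=C=O)(=C=O)(=C=O)(=C=O)=C=O | starting material
10 | (E)-1-bromoprop-1-ene | C/C=C/Br | starting material
11 | (E)-prop-1-en-1-yllithium (not isolated) | C/C=C/[Li] | intermediate
12 | lithium pentacarbonyl[(2E)-but-2-enoyl]chromate (not isolated) | [Li+].C/C=C/C([O-])=[Cr](=C=O)(=C=O)(=C=O)(=C=O)=C=O | intermediate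
13 | pentacarbonyl[(2E)-1-methoxybut-2-en-1-ylidene]chromium | C/C=C/C(OC)=[Cr](=C=O)(=C=O)(=C=O)(=C=O)=C=O | intermediate
14 | tricarbonylchromium complex of 15, Cr(CO)3 η6-bound to ring B (not isolated; written as the dot-joined pair) | COC(=O)c1c(C)cc(OC)c(C=O)c1Oc1cc(OC)cc(C)c1O.O=C=[Cr](=C=O)=C=O | intermediate
15 | methyl 3-formyl-2-(2-hydroxy-5-methoxy-3-methylphenoxy)-4-methoxy-6-methylbenzoate | COC(=O)c1c(C)cc(OC)c(C=O)c1Oc1cc(OC)cc(C)c1O | intermediate
16 | 3-formyl-2-(2-hydroxy-5-methoxy-3-methylphenoxy)-4-methoxy-6-methylbenzoic acid | OC(=O)c1c(C)cc(OC)c(C=O)c1Oc1cc(OC)cc(C)c1O | intermediate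
17 | 3,7-dimethoxy-1,9-dimethyl-11-oxo-11H-dibenzo[b,e][1,4]dioxepine-4-carbaldehyde | Cc1cc(OC)c(C=O)c2Oc3cc(OC)cc(C)c3OC(=O)c12 | intermediate
18 | 3-methylbut-2-enoyl chloride | CC(C)=CC(Cl)=O | starting material
19 | 3,7-dimethoxy-1,9-dimethyl-8-(3-methylbut-2-enoyl)-11-oxo-11H-dibenzo[b,e][1,4]dioxepine-4-carbaldehyde | Cc1cc(OC)c(C=O)c2Oc3cc(OC)c(C(=O)C=C(C)C)c(C)c3OC(=O)c12 | intermediate
20 | 3,7-dihydroxy-1,9-dimethyl-8-(3-methylbut-2-enoyl)-11-oxo-11H-dibenzo[b,e][1,4]dioxepine-4-carbaldehyde (not isolated) | Cc1cc(O)c(C=O)c2Oc3cc(O)c(C(=O)C=C(C)C)c(C)c3OC(=O)c12 | intermediate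
21 | mollicellin B | Cc1cc(O)c(C=O)c2c1C(=O)Oc1c(cc3c(c1C)C(=O)CC(C)(C)O3)O2 | target

**Step count.** Total: 11 steps. Longest linear sequence: 10 steps (steps 1–5 and 7–11, from methyl orsellinate); step 6 is a one-step side branch.

**Steps most likely to fail**

1. Step 7 (Proposed new method). The sequence may stall after alkyne insertion as a persistent aryloxycarbene, it may cyclise without CO uptake, a second alkyne may be incorporated, or the ynol ether may polymerise faster than it inserts. The fallback sets out from 3 and comes back at 17, bringing ring B in preformed at the quinone oxidation level by chemistry of established type. Phenol 3 (K2CO3, DMF, 23 °C) should displace bromide from 2-bromo-6-methyl-1,4-benzoquinone by addition–elimination to give methyl 3-formyl-4-methoxy-6-methyl-2-[(5-methyl-3,6-dioxocyclohexa-1,4-dien-1-yl)oxy]benzoate F1. Na2S2O4 in EtOAc/water should reduce it to methyl 2-(2,5-dihydroxy-3-methylphenoxy)-3-formyl-4-methoxy-6-methylbenzoate F2. LiI in refluxing EtOAc should free 2-(2,5-dihydroxy-3-methylphenoxy)-3-formyl-4-methoxy-6-methylbenzoic acid F3. EDC·HCl/DMAP at high dilution should close the lactone on the only hydroxyl within reach (B1) to give 7-hydroxy-3-methoxy-1,9-dimethyl-11-oxo-11H-dibenzo[b,e][1,4]dioxepine-4-carbaldehyde F4. MeI/K2CO3 in acetone should then methylate the remaining B4 phenol to give 17.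

2. Step 5. tert-Butoxide may substitute at the α-bromo ether carbon instead of eliminating, the second elimination may be incomplete, or the potassium acetylide of the product may add to the aldehyde of another molecule. The fallback sets out from 3 and comes back at 8, forming the C–O bond by copper-catalysed vinylic coupling instead of by alkene bromination. Phenol 3 and (2,2-dibromoethenyl)tri(propan-2-yl)silane (CuI, 2,2'-bipyridine, K3PO4, toluene, 110 °C) should give methyl 2-{[(Z)-1-bromo-2-(triisopropylsilyl)ethenyl]oxy}-3-formyl-4-methoxy-6-methylbenzoate F5. KOt-Bu in THF should eliminate HBr to give methyl 3-formyl-4-methoxy-6-methyl-2-{[(triisopropylsilyl)ethynyl]oxy}benzoate F6. Bu4NF in THF at −20 °C should remove the silyl group to give 8.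

3. Step 10. Acylation may be diverted to B3, conversion may be poor because AlCl3 is sequestered by the three carbonyl groups, or the lactone may be opened by the Lewis acid. The fallback sets out from 17 and comes back at 21, moving the acylation to the free phenol. BBr3 (CH2Cl2, −78 → 0 °C) should give 3,7-dihydroxy-1,9-dimethyl-11-oxo-11H-dibenzo[b,e][1,4]dioxepine-4-carbaldehyde F7. 3-Methylbut-2-enoic acid in MeSO3H/P2O5 at 60–70 °C should then effect O-acylation, Fries shift to B5 (para to the ether oxygen) and oxa-Michael closure to give 21.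

**Further compounds**

F1 | step 7 | methyl 3-formyl-4-methoxy-6-methyl-2-[(5-methyl-3,6-dioxocyclohexa-1,4-dien-1-yl)oxy]benzoate | COC(=O)c1c(C)cc(OC)c(C=O)c1OC1=CC(=O)C=C(C)C1=O
F2 | step 7 | methyl 2-(2,5-dihydroxy-3-methylphenoxy)-3-formyl-4-methoxy-6-methylbenzoate | COC(=O)c1c(C)cc(OC)c(C=O)c1Oc1cc(O)cc(C)c1O
F3 | step 7 | 2-(2,5-dihydroxy-3-methylphenoxy)-3-formyl-4-methoxy-6-methylbenzoic acid | OC(=O)c1c(C)cc(OC)c(C=O)c1Oc1cc(O)cc(C)c1O
F4 | step 7 | 7-hydroxy-3-methoxy-1,9-dimethyl-11-oxo-11H-dibenzo[b,e][1,4]dioxepine-4-carbaldehyde | Cc1cc(OC)c(C=O)c2Oc3cc(O)cc(C)c3OC(=O)c12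
F5 | step 5 | methyl 2-{[(Z)-1-bromo-2-(triisopropylsilyl)ethenyl]oxy}-3-formyl-4-methoxy-6-methylbenzoate | COC(=O)c1c(C)cc(OC)c(C=O)c1O/C(Br)=C/[Si](C(C)C)(C(C)C)C(C)C
F6 | step 5 | methyl 3-formyl-4-methoxy-6-methyl-2-{[(triisopropylsilyl)ethynyl]oxy}benzoate | COC(=O)c1c(C)cc(OC)c(C=O)c1OC#C[Si](C(C)C)(C(C)C)C(C)C
F7 | step 10 | 3,7-dihydroxy-1,9-dimethyl-11-oxo-11H-dibenzo[b,e][1,4]dioxepine-4-carbaldehyde | Cc1cc(O)c(C=O)c2Oc3cc(O)cc(C)c3OC(=O)c12
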